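Follow the open intermediate. It forks: with second intermediate it gives target, by itself it gives side product. Dividing the two rates removes time and the open intermediate's own level, and leaves the fork ratio, target made per side product made.

solid substrate 1.5 M; partner 2.00 equiv; protic impurity 0.300 M; time 8.0 min

1. the target standing at 8.0 min, as a percentage of the solid substrate charged
2. concentration of starting material in solution at 8.0 min, in percent of saturation

Which numbers must I know well? The coupling constant 0.018 L mol⁻¹ s⁻¹ and the side-step constant 0.065 s⁻¹ stand directly in the ratio, so the target in my reckoning moves with either as long as the ratio is small. The homocoupling constant 0.0058 L mol⁻¹ s⁻¹ enters under a root, as I balance the making of second intermediate against homocoupling. The partner's constant 0.0083 s⁻¹ also enters by a root, and pulls two ways, through making and through the partner's decay. The dissolution coefficient 0.0026 s⁻¹ and the solubility 0.67 M matter fully, as their product is the feed. The quench constant 0.040 L mol⁻¹ s⁻¹ and the forward constant 0.010 s⁻¹ count in part, through the share of starting material that goes forward.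

Now the number. At 4.00 min the flask's partner stands, by its decay, at 0.136 of its charge, and the balance gives second intermediate 0.541 M. So the fork ratio, this selectivity factor, the coupling rate over the side-step rate, is 0.150, and at that moment 0.130 of the open intermediate becomes target. At the charged impurity 0.455 of the starting material goes forward, and into a solution kept empty dissolution delivers at most 55.7% of the charge by 8.0 min. I commit to 3.30% of target. The forecast, on the ground “Open intermediate is quasi-steady”, gives 3.5% and 16.3% of saturation, its target higher than mine.

The flask gives 3.60% of target and 16.3% of saturation.

    starting material + protic impurity → quenched substrate (k1 = 0.040 L mol⁻¹ s⁻¹)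
    open intermediate + second intermediate → target (k2 = 0.018 L mol⁻¹ s⁻¹)
    starting material → open intermediate (k3 = 0.010 s⁻¹)
    open intermediate → side product (k4 = 0.065 s⁻¹)
    partner → second intermediate (k5 = 0.0083 s⁻¹)
    solid substrate ⇌ starting material, rate k6*(cs6 - [starting material]) while solid is left; crystals form when [starting material] > cs6 (cs6 = 0.67 M, k6 = 0.0026 s⁻¹)
    2 second intermediate → homo product (k7 = 0.0058 L mol⁻¹ s⁻¹)

In the flask side product stands at 21.3% of the charge at 8.00 min, so target per side product reads 0.169, above my fork ratio. The neighbour flask, charged with a quarter of the protic impurity, holds 27.9% side product. My fork ratio turns that into 4.18% target, the first flask's reading into 4.72%, and the neighbour's target stands at 4.72%.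

The numbers were chosen freely; the result is computed.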